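It is tempting to give a catalyst one time constant, yet J goes round a cycle of 3 waits in series, and one of them stretches as D falls.

the same everywhere: D 20 mM; J 0.40 mM; time 1.0 min
- blue: temperature 0 °C
- ochre: temperature −30 °C
- grey: temperature 30 °C

    D.J → Z (k1 = 10.5 s⁻¹, Ea1 = 63.0 kJ mol⁻¹)
    Z ⇌ J + G (K2 = 0.581 M, k2 = 3.25 s⁻¹, Ea2 = 54.0 kJ mol⁻¹, ΔH2 = −4.00 kJ mol⁻¹)
    2 D → D2 (k3 = 0.00412 L mol⁻¹ s⁻¹, Ea3 = 51.0 kJ mol⁻¹)
    D + J ⇌ D.J (K4 = 45.1 L mol⁻¹, k4 = 116 L mol⁻¹ s⁻¹, Ea4 = 42.0 kJ mol⁻¹, ΔH4 = 4.00 kJ mol⁻¹)
    E ⇌ G, rate k5*(cs5 - [G]) while solid is left; crystals form when [G] > cs5 (cs5 = 16 mM, k5 = 3.13 s⁻¹)
    (constants at 0 °C)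

- percent here means D units held: one D2 counts as two
- what is said of G includes E
- for a step with 2 of a species take k times the square, and two of it per event
- E is a solid; its amount is given per volume of the solution
- constants are those at 0 °C; use the activation energies and enthalpies for any other temperature

- which flask leads in amount of G, in percent of the D charged ("all alike" within 1.5 percentage points) (blue / ochre / grey / all alike)
- how much G is there at the end, in percent of the D charged: blue
- how much G is there at the end, in percent of the D charged: ochre
- how much G is there at the end, in percent of the D charged: grey

We reckon the pace of that cycle at the start of each flask, with the constants moved to each temperature. J waits to be caught by D, a wait that goes as one over the amount of D and is lengthened by the D.J that falls back; D.J waits to become Z; Z waits to release G and J. Added up, one round of the cycle (one turnover) takes 0.940 s in blue, 16.9 s in ochre and 0.110 s in grey.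

The reach in ochre, 0.0708, is the catalyst charge times the time, divided by the D charge times one round: the share of D the catalyst could turn over at its starting pace. Blue has a reach of 1.28 and grey 10.9. A reach of one marks the crossing, at which the starting pace just covers the D charge, the limiting reagent, in the time.

Ochre lies far below the crossing, so its D stays near the charge, its pace holds, and we expect G of about 7.08%. Grey lies far above it, so we expect G close to the D charged, and we expect grey to lead. Blue sits beside the crossing, and there one number is not enough, because the wait for D stretches as D falls. Summing the rounds over falling D, blue reaches 80.0% conversion at 0.988 min, and that is our figure for blue.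

The forecast names grey, with 79.4% in blue, 6.4% in ochre and 99.5% in grey, giving ochre “about three slow turnovers per catalyst, including a start-up lag”. Its ochre figure is lower than ours.

The simulation gives grey as the leader, with 79.5% in blue, 6.42% in ochre and 99.6% in grey, so the forecast stands; grey's G moves by 5 points when J falls to 0.0938 mM. Ochre's G is 0.907 of its reach. The neighbouring flask is ochre with 0.68 mM of J. Our round time holds no J, so the neighbour's reach grows with the catalyst charge to 0.120. Its G comes to 10.8%, which is 0.900 of that reach.

The rate constants are invented; the run is a simulation.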